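The bond opened is the one between C-4 of ring A (the 1,4-phenylene carbon para to its ether oxygen) and the neighbouring CH2 of the two-carbon bridge that leads to C-6 of quinone ring D. Read backwards as an aryl iodide plus a ring-D vinyl group, this bond is formed by an intramolecular Mizoroki–Heck reaction that closes the 18-membered ring (18-endo) as an E-stilbene in one operation. The precursor is the open A–O–B–CH2CH2–C–O–D chain: a 4-iodophenyl ether on ring B, a styrene on ring D flanked by benzyloxy and aryloxy groups, and all three phenolic oxygens benzylated, so that one hydrogenation later saturates the bridge and removes every benzyl group.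

Key step: step 11

Remarks on the chemistry:
- Ring labels: A = 1,4-phenylene; B = the phenol-bearing ring; C = 1,3-phenylene; D = quinone ring (C-1/C-4 carbonyls, C-2 OMe, C-5 aryloxy, C-6 bridge carbon).
- Assumption on stereochemistry: the target has no stereocentre and is achiral, so no enantioselective step is needed. The only stereo-element in the route is the E double bond of 18, which step 12 removes.
- Assumption on supply: 2-fluoro-4-hydroxy-5-methoxybenzaldehyde (6-fluorovanillin) and 3-(hydroxymethyl)phenol are taken as purchasable. Ring D is built from the former, so that the aryl ether can be made by fluoride displacement on a formyl-activated arene that already carries both benzyl ethers.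

Step 1
Reactants: 1 3,4-dihydroxybenzaldehyde
Product: 2 4-(benzyloxy)-3-hydroxybenzaldehyde
Conditions: BnBr (1.0 eq), NaHCO3, NaI (cat.), DMF, 40 °C
Reagents that add atoms: benzyl bromide, BrCc1ccccc1
Why: The 4-OH, para to the formyl group, is the more acidic phenol, so a weak base should alkylate it selectively (regioselective Williamson etherification).

Step 2
Reactants: 2 4-(benzyloxy)-3-hydroxybenzaldehyde; 3 4-iodophenylboronic acid
Product: 4 4-(benzyloxy)-3-(4-iodophenoxy)benzaldehyde
Conditions: Cu(OAc)2 (2 eq), pyridine, 4 Å MS, CH2Cl2, air, rt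
Reagents that add atoms: none
Why: Chan–Lam coupling transfers the aryl group from boron to the phenol oxygen through copper at room temperature, conditions under which the C–I bond should stay intact.

Step 3
Reactants: 5 3-(hydroxymethyl)phenol
Product: 6 (3-hydroxybenzyl)triphenylphosphonium bromide
Conditions: PPh3·HBr, MeCN, reflux
Reagents that add atoms: triphenylphosphine hydrobromide, [Br-].[PH+](c1ccccc1)(c1ccccc1)c1ccccc1
Why: The benzylic alcohol is activated by HBr and captured by triphenylphosphine to give the phosphonium salt, while the phenol does not react.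

Step 4
Reactants: 4 4-(benzyloxy)-3-(4-iodophenoxy)benzaldehyde; 6 (3-hydroxybenzyl)triphenylphosphonium bromide
Product: 8 3-{2-[4-(benzyloxy)-3-(4-iodophenoxy)phenyl]ethenyl}phenol (E/Z mixture), via phosphonium ylide 7 (not isolated)
Conditions: KOtBu (2.2 eq), THF, 0 °C to rt; then dil. HCl
Reagents that add atoms: none
Why: Wittig olefination in which the second equivalent of base holds the phenol as its phenoxide; the alkene geometry is irrelevant because the double bond is reduced in step 5.

Step 5
Reactants: 8 3-{2-[4-(benzyloxy)-3-(4-iodophenoxy)phenyl]ethenyl}phenol (E/Z mixture)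
Product: 9 3-{2-[4-(benzyloxy)-3-(4-iodophenoxy)phenyl]ethyl}phenol
Conditions: TsNHNH2, NaOAc, DME–H2O, reflux
Reagents that add atoms: none
Why: Diimide generated in situ delivers H2 in a concerted manner to the C=C bond only, so the aryl iodide and the benzyl ether should survive (diimide reduction).

Step 6
Reactants: 10 2-fluoro-4-hydroxy-5-methoxybenzaldehyde
Product: 12 2-fluoro-5-methoxybenzene-1,4-diol, via aryl formate 11 (not isolated)
Conditions: 30% H2O2 (1.2 eq), NaOH (2 eq), H2O, N2, 0 °C to rt; then dil. HCl
Reagents that add atoms: hydrogen peroxide, OO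
Why: Dakin oxidation: hydroperoxide adds to the aldehyde of the para-hydroxybenzaldehyde, the electron-rich aryl group migrates to oxygen, and the formate is hydrolysed in the basic medium.

Step 7
Reactants: 12 2-fluoro-5-methoxybenzene-1,4-diol
Product: 13 1,4-bis(benzyloxy)-2-fluoro-5-methoxybenzene
Conditions: BnBr (2.2 eq), K2CO3, DMF, N2, 50 °C
Reagents that add atoms: benzyl bromide, BrCc1ccccc1
Why: Williamson etherification of both phenoxides under inert gas, which keeps the hydroquinone from oxidising before it is capped.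

Step 8
Reactants: 13 1,4-bis(benzyloxy)-2-fluoro-5-methoxybenzene
Product: 15 3,6-bis(benzyloxy)-2-fluoro-5-methoxybenzaldehyde, via aryllithium 14 (not isolated)
Conditions: LDA (1.3 eq), THF, −78 °C; DMF, −78 to 0 °C; H2O
Reagents that add atoms: N,N-dimethylformamide, CN(C)C=O
Why: Directed ortho-metalation: the ring hydrogen between fluorine and benzyloxy is the most acidic, an amide base at −78 °C should leave the benzylic CH2 groups alone, and DMF formylates the aryllithium.

Step 9
Reactants: 9 3-{2-[4-(benzyloxy)-3-(4-iodophenoxy)phenyl]ethyl}phenol; 15 3,6-bis(benzyloxy)-2-fluoro-5-methoxybenzaldehyde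
Product: 16 3,6-bis(benzyloxy)-2-(3-{2-[4-(benzyloxy)-3-(4-iodophenoxy)phenyl]ethyl}phenoxy)-5-methoxybenzaldehyde
Conditions: Cs2CO3, DMSO, Ar, 110 °C
Reagents that add atoms: none
Why: Nucleophilic aromatic substitution in which the phenoxide adds at the C–F carbon ortho to the formyl group and fluoride leaves from the formyl-stabilised Meisenheimer adduct, while the unactivated aryl iodide should not be displaced.

Step 10
Reactants: 16 3,6-bis(benzyloxy)-2-(3-{2-[4-(benzyloxy)-3-(4-iodophenoxy)phenyl]ethyl}phenoxy)-5-methoxybenzaldehyde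
Product: 17 1,4-bis(benzyloxy)-2-(3-{2-[4-(benzyloxy)-3-(4-iodophenoxy)phenyl]ethyl}phenoxy)-3-ethenyl-5-methoxybenzene
Conditions: Ph3PCH3Br, KOtBu, THF, 0 °C to rt
Reagents that add atoms: methyltriphenylphosphonium bromide, [Br-].C[P+](c1ccccc1)(c1ccccc1)c1ccccc1
Why: Wittig methylenation with the smallest unstabilised ylide should reach the doubly ortho-substituted aldehyde and is inert toward the aryl iodide.

Step 11
Reactants: 17 1,4-bis(benzyloxy)-2-(3-{2-[4-(benzyloxy)-3-(4-iodophenoxy)phenyl]ethyl}phenoxy)-3-ethenyl-5-methoxybenzene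
Product: 18 tri-O-benzyl macrocyclic (E)-stilbene (18-membered ring: ring D C-2–O–ring C–CH2CH2–ring B–O–ring A–CH=CH–ring D C-3)
Conditions: Pd(OAc)2 (20 mol %), n-Bu4NCl, K2CO3, DMF, 85 °C, 2 mM, slow addition of 17
Reagents that add atoms: none
Why: Pd(0) formed in situ inserts into the ring-A C–I bond, the arylpalladium species adds syn across the ring-D vinyl group with the aryl group going to the terminal CH2 carbon, and after C–C rotation syn β-hydride elimination releases the E-stilbene while carbonate takes up HI and returns Pd(0). The closest known reaction type is the intramolecular Mizoroki–Heck macrocyclisation of an aryl iodide onto a terminal styrene under ligand-free phase-transfer conditions. The one ring formed is the 18-membered macrocycle, closed in the endo mode (18-endo-trig) because both alkene carbons end up inside the ring. No stereocentre is created; the E geometry follows from the syn-insertion/syn-elimination sequence and is erased in step 12 in any case. The step needs regioselectivity for the terminal vinyl carbon, which the benzyloxy and aryloxy groups on either side of the vinyl group secure by shielding the internal carbon, and ring closure over oligomerisation, which the 2 mM concentration and slow addition favour.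

Step 12
Reactants: 18 tri-O-benzyl macrocyclic (E)-stilbene
Product: 20 target quinone CNP0332646.0, via macrocyclic hydroquinone 19 (not isolated)
Conditions: H2 (1 atm), 10% Pd/C, THF–MeOH, rt; filter, evaporate; Ag2O, Na2SO4, CH2Cl2, rt
Reagents that add atoms: none
Why: Heterogeneous hydrogenation should saturate the stilbene and hydrogenolyse the three benzyl ethers in one operation, and silver(I) oxide then oxidises only the para-hydroquinone to the quinone, leaving the ring-B monophenol untouched.

Compound list
1 | 3,4-dihydroxybenzaldehyde | O=Cc1ccc(O)c(O)c1 | starting material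
2 | 4-(benzyloxy)-3-hydroxybenzaldehyde | O=Cc1ccc(OCc2ccccc2)c(O)c1 | intermediate
3 | 4-iodophenylboronic acid | OB(O)c1ccc(I)cc1 | starting material
4 | 4-(benzyloxy)-3-(4-iodophenoxy)benzaldehyde | O=Cc1ccc(OCc2ccccc2)c(Oc2ccc(I)cc2)c1 | intermediate
5 | 3-(hydroxymethyl)phenol | OCc1cccc(O)c1 | starting material
6 | (3-hydroxybenzyl)triphenylphosphonium bromide | [Br-].Oc1cccc(C[P+](c2ccccc2)(c2ccccc2)c2ccccc2)c1 | intermediate
7 | potassium 3-[(triphenylphosphoranylidene)methyl]phenolate (phosphonium ylide) | [K+].[O-]c1cccc(C=P(c2ccccc2)(c2ccccc2)c2ccccc2)c1 | intermediate (not isolated)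
8 | 3-{2-[4-(benzyloxy)-3-(4-iodophenoxy)phenyl]ethenyl}phenol, E/Z mixture | Oc1cccc(C=Cc2ccc(OCc3ccccc3)c(Oc3ccc(I)cc3)c2)c1 | intermediate
9 | 3-{2-[4-(benzyloxy)-3-(4-iodophenoxy)phenyl]ethyl}phenol | Oc1cccc(CCc2ccc(OCc3ccccc3)c(Oc3ccc(I)cc3)c2)c1 | intermediate
10 | 2-fluoro-4-hydroxy-5-methoxybenzaldehyde | O=Cc1cc(OC)c(O)cc1F | starting material
11 | 2-fluoro-4-hydroxy-5-methoxyphenyl formate | O=COc1cc(OC)c(O)cc1F | intermediate (not isolated)
12 | 2-fluoro-5-methoxybenzene-1,4-diol | Oc1cc(OC)c(O)cc1F | intermediate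
13 | 1,4-bis(benzyloxy)-2-fluoro-5-methoxybenzene | COc1cc(OCc2ccccc2)c(F)cc1OCc1ccccc1 | intermediate
14 | [2,5-bis(benzyloxy)-6-fluoro-3-methoxyphenyl]lithium | COc1cc(OCc2ccccc2)c(F)c([Li])c1OCc1ccccc1 | intermediate (not isolated)
15 | 3,6-bis(benzyloxy)-2-fluoro-5-methoxybenzaldehyde | COc1cc(OCc2ccccc2)c(F)c(C=O)c1OCc1ccccc1 | intermediate
16 | 3,6-bis(benzyloxy)-2-(3-{2-[4-(benzyloxy)-3-(4-iodophenoxy)phenyl]ethyl}phenoxy)-5-methoxybenzaldehyde | COc1cc(OCc2ccccc2)c(Oc2cccc(CCc3ccc(OCc4ccccc4)c(Oc4ccc(I)cc4)c3)c2)c(C=O)c1OCc1ccccc1 | intermediate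
17 | 1,4-bis(benzyloxy)-2-(3-{2-[4-(benzyloxy)-3-(4-iodophenoxy)phenyl]ethyl}phenoxy)-3-ethenyl-5-methoxybenzene (seco aryl iodide/styrene) | COc1cc(OCc2ccccc2)c(Oc2cccc(CCc3ccc(OCc4ccccc4)c(Oc4ccc(I)cc4)c3)c2)c(C=C)c1OCc1ccccc1 | intermediate
18 | tri-O-benzyl macrocyclic (E)-stilbene; 18-membered ring, ring D as 1,4-bis(benzyloxy)-5-methoxybenzene with the ring-C ether oxygen on C-2 and the E-CH=CH link to ring A on C-3, ring B carrying OBn para to its CH2CH2 link | COc1cc(OCc2ccccc2)c2c(/C=C/c3ccc(cc3)Oc3cc(ccc3OCc3ccccc3)CCc3cccc(c3)O2)c1OCc1ccccc1 | intermediate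
19 | macrocyclic hydroquinone; as 18 with CH2CH2 in place of CH=CH and OH in place of each OBn | COc1cc(O)c2c(CCc3ccc(cc3)Oc3cc(ccc3O)CCc3cccc(c3)O2)c1O | intermediate (not isolated)
20 | CNP0332646.0; macrocyclic 2-methoxy-1,4-benzoquinone with the ring-C ether oxygen on C-5, the CH2CH2 bridge to ring A on C-6 and a free phenol on ring B | COC1=CC(=O)C2=C(CCc3ccc(cc3)Oc3cc(ccc3O)CCc3cccc(c3)O2)C1=O | target

Total step count: 12. Longest linear sequence: 8 steps (steps 1, 2, 4, 5, 9, 10, 11, 12).

Steps most likely to fail

1. Step 11 (Heck macrocyclisation). Intermolecular coupling to oligomers or reductive loss of iodine may outrun closure of the 18-membered ring. Fallback: the same aryl–carbon bond is made by sp3–sp2 coupling instead. Setting out from 17, 9-BBN (THF, rt) should hydroborate the vinyl group at its terminal carbon to give the B-alkyl-9-BBN borane F1. A B-alkyl Suzuki–Miyaura macrocyclisation (Pd(dppf)Cl2, Cs2CO3, DMF–THF–H2O, high dilution, 60 °C) should then give the saturated tri-O-benzyl macrocycle F2. Hydrogenolysis of F2 (H2, Pd/C) returns to the route at hydroquinone 19.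

2. Step 9 (fluoride displacement). Substitution on the electron-rich ring may be slow, and at the temperature needed, benzyl transfer from the ortho-formyl benzyl ether to the phenoxide may compete. Fallback: the ring is activated at the quinone oxidation level. Setting out from 15, BCl3 with pentamethylbenzene (CH2Cl2, −78 °C) removes both benzyl groups to give 2-fluoro-3,6-dihydroxy-5-methoxybenzaldehyde F3. Ag2O oxidises it to 2-fluoro-3-formyl-5-methoxy-1,4-benzoquinone F4. Phenol 9 should displace fluoride from F4 by addition–elimination at room temperature (K2CO3, MeCN) to give the aryloxy formylquinone F5. Na2S2O4 reduces F5 to the hydroquinone aldehyde F6, and BnBr/K2CO3 in DMF returns to the route at 16.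

3. Step 8 (directed lithiation–formylation). Metalation may occur in part at the ring position between methoxy and benzyloxy, or the ortho-fluoro aryllithium may lose LiF on warming. Fallback: the site is fixed by a halogen before metalation. Setting out from 10, Br2 (NaOAc, AcOH) should brominate the only free position ortho to the phenol to give 3-bromo-2-fluoro-4-hydroxy-5-methoxybenzaldehyde F7. Dakin oxidation (H2O2, NaOH) gives 3-bromo-2-fluoro-5-methoxybenzene-1,4-diol F8, and BnBr/K2CO3 gives 1,4-bis(benzyloxy)-3-bromo-2-fluoro-5-methoxybenzene F9. Bromine–lithium exchange on F9 (n-BuLi, THF, −78 °C) returns to the route at aryllithium 14, which DMF converts to 15.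

Further compounds
F1 | step 11 | 9-{2-[3,6-bis(benzyloxy)-2-(3-{2-[4-(benzyloxy)-3-(4-iodophenoxy)phenyl]ethyl}phenoxy)-5-methoxyphenyl]ethyl}-9-borabicyclo[3.3.1]nonane | COc1cc(OCc2ccccc2)c(Oc2cccc(CCc3ccc(OCc4ccccc4)c(Oc4ccc(I)cc4)c3)c2)c(CCB2C3CCCC2CCC3)c1OCc1ccccc1
F2 | step 11 | saturated tri-O-benzyl macrocycle (18 with CH2CH2 in place of CH=CH) | COc1cc(OCc2ccccc2)c2c(CCc3ccc(cc3)Oc3cc(ccc3OCc3ccccc3)CCc3cccc(c3)O2)c1OCc1ccccc1
F3 | step 9 | 2-fluoro-3,6-dihydroxy-5-methoxybenzaldehyde | COc1cc(O)c(F)c(C=O)c1O
F4 | step 9 | 2-fluoro-3-formyl-5-methoxy-1,4-benzoquinone | COC1=CC(=O)C(F)=C(C=O)C1=O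
F5 | step 9 | 2-(3-{2-[4-(benzyloxy)-3-(4-iodophenoxy)phenyl]ethyl}phenoxy)-3-formyl-5-methoxy-1,4-benzoquinone | COC1=CC(=O)C(Oc2cccc(CCc3ccc(OCc4ccccc4)c(Oc4ccc(I)cc4)c3)c2)=C(C=O)C1=O
F6 | step 9 | 2-(3-{2-[4-(benzyloxy)-3-(4-iodophenoxy)phenyl]ethyl}phenoxy)-3,6-dihydroxy-5-methoxybenzaldehyde | COc1cc(O)c(Oc2cccc(CCc3ccc(OCc4ccccc4)c(Oc4ccc(I)cc4)c3)c2)c(C=O)c1O
F7 | step 8 | 3-bromo-2-fluoro-4-hydroxy-5-methoxybenzaldehyde | O=Cc1cc(OC)c(O)c(Br)c1F
F8 | step 8 | 3-bromo-2-fluoro-5-methoxybenzene-1,4-diol | Oc1cc(OC)c(O)c(Br)c1F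
F9 | step 8 | 1,4-bis(benzyloxy)-3-bromo-2-fluoro-5-methoxybenzene | COc1cc(OCc2ccccc2)c(F)c(Br)c1OCc1ccccc1
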